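(The numbers are invented; the flask was simulated.)

There are 5 questions here, and I would answer them with one ratio, reckoned before any run.

| setting | ochre | grey | teal | amber |
|---|---|---|---|---|
| starting material | 0.0010 M | 0.0010 M | 0.0010 M (fed, over 1.5 min) | 0.0010 M (fed, over 1.5 min) |
| partner | 1.10 mM | 1.10 mM | 1.10 mM | 1.10 mM |
| free catalyst | 1.7 µM | 1.7 µM | 1.7 µM | 1.7 µM |
| time | 8.0 min | 8.0 min | 8.0 min | 8.0 min |
| remark | everything together at the start at 5 °C, warmed to 35 °C at 1.5 min | everything together at the start | all else is in the flask from the start; the feed brings no volume worth counting | the addition at 5 °C, then warmed to 35 °C; the feed brings no volume worth counting |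
| temperature |  | 35 °C | 35 °C |  |

    starting material + free catalyst → free catalyst + open intermediate (k1 = 38000 L mol⁻¹ s⁻¹, Ea1 = 8.00 kJ mol⁻¹)
    free catalyst + open intermediate ⇌ catalyst intermediate (K2 = 340 L mol⁻¹, k2 = 1.1 × 10⁵ L mol⁻¹ s⁻¹, Ea2 = 20.0 kJ mol⁻¹, ΔH2 = −49.0 kJ mol⁻¹)
    partner + catalyst intermediate → free catalyst + target (k3 = 1.4 × 10⁵ L mol⁻¹ s⁻¹, Ea3 = 26.0 kJ mol⁻¹)
    open intermediate → side product A (k4 = 0.027 s⁻¹, Ea4 = 72.0 kJ mol⁻¹)
    starting material + open intermediate → side product B (k5 = 12 L mol⁻¹ s⁻¹, Ea5 = 49.0 kJ mol⁻¹)
    (constants at 35 °C)

- a species is counted by the starting material in it: one side product B counts as two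
- at 35 °C the constants are as listed, elsewhere as the activation energies and enthalpies make them

- which flask leads in share of target in target plus side product A ("all alike" within 1.5 percentage points) (ochre / grey / teal / amber / all alike)
- share of target in target plus side product A at the end, ochre
- share of target in target plus side product A at the end, grey
- share of target in target plus side product A at the end, teal
- share of target in target plus side product A at the end, amber

The share asked for is made at the open intermediate, which leaks to side product A or is captured by free catalyst; what it loses to side product B counts on neither side of the share. Capture runs at the binding frequency, 0.187 s⁻¹ with catalyst as charged, times the chance that the catalyst intermediate goes on with partner, at 154 s⁻¹, rather than falling back, at 324 s⁻¹. At 35 °C that makes 0.0603 s⁻¹ against a leak of 0.027 s⁻¹. Their quotient, capture frequency over leak frequency, is my capture ratio, a selectivity factor: 2.23 at the start, and a ratio r gives a share of r/(1+r), here 69.0 %.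

Capture slows as partner is used. At 0.5 of its charge the ratio is 1.33, smaller by a factor 1.68, and the mean of the two shares puts grey at 63.1 %. The ratio holds neither starting material nor feed time, so I give teal the same figure.

At 5 °C the leak is 0.00130 s⁻¹, while capture stays near 0.0600 s⁻¹. The cold ratio is therefore 46.0, a share of 97.9 %. Opening takes 21.7 s and capture 16.7 s, so over 90 s I expect 9.57 % of ochre to remain unconverted at warming. Counting everything converted as target, I reckon ochre's partner then at 0.196 mM, which gives a hot ratio of 0.541, and I reckon ochre's share at 91.9 %. Averaging over the feed, I reckon amber at 38.5 % unconverted at warming, with 0.485 mM of partner, and its share at 81.2 %.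

The forecast names ochre, with 88 %, 62.6 %, 62.8 % and 75.5 % for ochre, grey, teal and amber, on the ground that “Ochre makes about 80% of its target cold”; my ochre stands higher, and so does my amber.

The flasks give 88.4 %, 62.4 %, 62.5 % and 76.5 % in that order, so ochre leads. At warming, after 1.50 min, ochre still holds 14.8 % as starting material plus open intermediate, more than my 9.57 %. Ochre's partner stands at that moment at 26.6 % of its charge, and with that partner, catalyst as charged and the constants of 35 °C, the capture ratio is 0.778, a share of 43.8 %. On a repeat of ochre I would read partner at warming.

In the neighbour of ochre with 0.0044 M of partner, my reckoned remainder meets a hot ratio of 4.17, and with the cold share kept I reckon 96.2 %. That flask gives 97.4 %.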